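**Retrosynthetic overview**

1. The two C15–O acyl bonds are cut (iterative Shiina esterification). All three drimane units then come from one ether building block 31, used once as alcohol 34 (unit 1) and twice as acid 32 (units 2 and 3).
2. 31 is cut at C11–O: reductive etherification of aldehyde 20 with silyl ether 30, a natural-configured, differentially esterified isocitrate made from (R)-malic acid by Frater–Seebach alkylation.
3. The albicanol unit comes from C9 ketone 13: enol triflate, carbonylation (C11), deconjugative protonation (C8=C12, 9α-H). The C6 oxygen is removed through its enol triflate after C5 epimerisation.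
4. The strategy rests on the contiguous triad C4 (CH3, C15H2O)–C5–C10 (quaternary, CH3) of ring A. Ring B's C10 methyl, C12 and C9 carbonyl are already present in 2,6-dimethylbenzoquinone, so C1–C10 and C4–C5 are made in one catalytic asymmetric Diels–Alder reaction.
5. Ring order: ring B is the quinone ring; ring A is closed onto it in step 4; no other ring is formed.

Key step: step 4

Convention: the bicyclic units carry drimane numbering (C1–C10 decalin, C11 on C9, C12 on C8, C15 = oxygenated carbon on C4; β = face of the C10 methyl). Isocitrate carbons are C1' (O-bearing), C2' (central) and C3' (CH2), and each carboxyl is named after the carbon that carries it.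

Assumption: the (R)-prolinol-derived oxazaborolidinium ion is taken to expose the quinone face that gives the 10S adduct 7; the sense could not be derived with certainty, and the (S)-catalyst is equally available if a first run shows the opposite.

**Route**

Step 1
Reactants: 1 acrolein; 2 ethyl 2-(triphenylphosphoranylidene)propanoate
Product: 3 ethyl (2E)-2-methylpenta-2,4-dienoate
Conditions: CH2Cl2, 0 °C → rt
Reagents that add atoms: none
Why: Wittig olefination with a stabilised ylide should give the E trisubstituted alkene (ester trans to the vinyl group), the geometry that later puts CH2O outside and CH3 inside the diene.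

Step 2
Reactants: 3 ethyl (2E)-2-methylpenta-2,4-dienoate
Product: 4 (2E)-2-methylpenta-2,4-dien-1-ol
Conditions: iBu2AlH (2.2 equiv), CH2Cl2, −78 → 0 °C; Rochelle salt work-up
Reagents that add atoms: none
Why: DIBAL reduction of a conjugated ester proceeds by 1,2-addition only, so the diene and its E geometry are kept.

Step 3
Reactants: 4 (2E)-2-methylpenta-2,4-dien-1-ol
Product: 5 (E)-5-(tert-butyldimethylsilyloxy)-4-methylpenta-1,3-diene
Conditions: TBSCl, imidazole, CH2Cl2, 0 °C → rt
Reagents that add atoms: tert-butyldimethylsilyl chloride, CC(C)(C)[Si](C)(C)Cl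
Why: Silylation of a primary allylic alcohol (silyl ether formation) is routine and masks C15–OH through to the assembly.

Step 4
Reactants: 5 (E)-5-(tert-butyldimethylsilyloxy)-4-methylpenta-1,3-diene; 6 2,6-dimethyl-1,4-benzoquinone
Product: 7 cis-fused adduct, (4aR,5R,8aS)-5-[(tert-butyldimethylsilyl)oxymethyl]-2,5,8a-trimethyl-4a,5,8,8a-tetrahydronaphthalene-1,4-dione (6,9-dione; 5β-H, 10β-CH3, 4β-CH3, 4α-CH2OTBS)
Conditions: (R)-3,3-diphenyl-1-(2-methylphenyl)tetrahydro-1H,3H-pyrrolo[1,2-c][1,3,2]oxazaborole·HN(SO2CF3)2 (20 mol %), 5 (1.5 equiv), CH2Cl2, −78 → −40 °C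
Reagents that add atoms: none
Why: The protonated oxazaborolidine binds the quinone carbonyl flanked by two CH groups (the future C6, less hindered and more basic) and lowers the LUMO of the adjacent methyl-bearing C=C for a concerted, asynchronous endo [4+2] with the s-cis diene; the closest known reaction type is the oxazaborolidinium- or Ti–BINOL-catalysed quinone Diels–Alder reaction. Ring A closes in this single intermolecular cycloaddition by forming C1–C10 (CH2 terminus to the methyl-bearing β-carbon) and C4–C5 (disubstituted terminus to the α-carbon), the pairing of the larger frontier coefficients, which also avoids joining two fully substituted carbons. C10 is set by the catalyst-selected quinone face, C5 follows from suprafacial addition (cis fusion), and C4 follows from the E-diene geometry under endo approach, which places the outside CH2OTBS cis to the ring B carbonyls (α) and the inside methyl cis to the C10 methyl (β). The step needs regio-, endo- and enantioface selectivity: carbonyl coordination plus sterics secure the first, secondary orbital overlap under Lewis-acid catalysis the second, and aryl shielding by the catalyst the third. The inside methyl disfavours the s-cis conformer and slows the reaction, which the strongly activating cationic catalyst is meant to offset.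

Step 5
Reactants: 7 cis-fused adduct
Product: 8 cis-fused saturated 6,9-dione (C2=C3 kept; mixture at C8)
Conditions: Zn dust, AcOH, THF, 0 °C → rt
Reagents that add atoms: none
Why: Dissolving-metal reduction (Zn/AcOH) of an ene-dione takes place at the electron-poor C7=C8 bond only, leaving the isolated C2=C3 alkene; C8 forms as a mixture that step 6 levels.

Step 6
Reactants: 8 cis-fused saturated 6,9-dione
Product: 9 trans-fused 6,9-dione (5α-H, 8α-CH3)
Conditions: NaOMe (0.2 equiv), MeOH, rt
Reagents that add atoms: none
Why: Base-catalysed epimerisation through the C6 and C9 enolates should settle on the trans-decalin (5α-H) with the equatorial 8α-methyl, because both chair forms of the cis isomer keep a syn-axial clash and add the gauche strain of cis fusion.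

Step 7
Reactants: 9 trans-fused 6,9-dione
Product: 11 C6 enol triflate (C6=C7; C9 ketone kept), via potassium C6 enolate 10 (not isolated)
Conditions: KN(SiMe3)2 (1.05 equiv), THF, −78 °C; PhNTf2, −78 → 0 °C
Reagents that add atoms: N-phenylbis(trifluoromethanesulfonimide), O=S(=O)(N(c1ccccc1)S(=O)(=O)C(F)(F)F)C(F)(F)F
Why: Kinetic deprotonation takes the only methylene α to a carbonyl (C7; C5 and C8 are hindered methines), and O-sulfonylation of the enolate (enol triflate formation) marks C6 without any nucleophile having to reach the shielded C6 carbonyl.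

Step 8
Reactants: 11 C6 enol triflate
Product: 12 2,6-dien-9-one (C6 deoxygenated)
Conditions: Pd(OAc)2 (5 mol %), PPh3 (10 mol %), HCO2H, Bu3N, DMF, 60 °C
Reagents that add atoms: none
Why: Palladium-catalysed formate reduction of a vinyl triflate (oxidative addition, decarboxylation of the formate to a hydride, reductive elimination) removes the C6 oxygen and does not touch C5.

Step 9
Reactants: 12 2,6-dien-9-one
Product: 13 saturated C9 ketone, 15-(tert-butyldimethylsilyloxy)-11-nordriman-9-one
Conditions: H2 (3 atm), Pd/C (10 wt %), EtOAc, rt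
Reagents that add atoms: none
Why: Heterogeneous catalytic hydrogenation saturates the two cis-disubstituted alkenes (C2=C3, C6=C7), creates no stereocentre and leaves the hindered C9 ketone and the silyl ether alone.

Step 10
Reactants: 13 saturated C9 ketone
Product: 15 C9 enol triflate (C8=C9), via potassium C9 enolate 14 (not isolated)
Conditions: KN(SiMe3)2 (1.3 equiv), THF, −78 → 0 °C; PhNTf2, 0 °C → rt
Reagents that add atoms: N-phenylbis(trifluoromethanesulfonimide), O=S(=O)(N(c1ccccc1)S(=O)(=O)C(F)(F)F)C(F)(F)F
Why: The C9 ketone can enolise only towards C8 because C10 is quaternary, so enol triflate formation gives one regioisomer, as it does for 2,2,6-trimethylcyclohexanone.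

Step 11
Reactants: 15 C9 enol triflate
Product: 16 methyl 15-(tert-butyldimethylsilyloxy)drim-8-en-11-oate
Conditions: Pd(OAc)2 (10 mol %), 1,3-bis(diphenylphosphino)propane (10 mol %), CO (1 atm), MeOH, Et3N, DMF, 70 °C
Reagents that add atoms: carbon monoxide, [C-]#[O+]; methanol, CO
Why: Palladium-catalysed methoxycarbonylation of the vinyl triflate (CO insertion into the vinyl–palladium bond, methanolysis) adds C11 at the ester oxidation level.

Step 12
Reactants: 16 methyl 15-(tert-butyldimethylsilyloxy)drim-8-en-11-oate
Product: 18 methyl 15-(tert-butyldimethylsilyloxy)drim-8(12)-en-11-oate (9α-H), via lithium dienolate 17 (not isolated)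
Conditions: LiN(iPr)2 (2 equiv), THF–DMPU, −78 → −40 °C; AcOH, −78 °C
Reagents that add atoms: none
Why: Deconjugative protonation: the amide base removes a proton from the C12 methyl, the γ-position syn to the ester as in β-cyclogeranates, and kinetic protonation of the exocyclic dienolate at C9 from the α face, anti to the axial 10β-methyl, sets 9α-H with the equatorial 9β-ester, which is also the more stable C9 epimer.

Step 13
Reactants: 18 methyl 15-(tert-butyldimethylsilyloxy)drim-8(12)-en-11-oate
Product: 19 15-(tert-butyldimethylsilyloxy)drim-8(12)-en-11-ol (15-silyloxyalbicanol)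
Conditions: LiAlH4, Et2O, 0 °C
Reagents that add atoms: none
Why: Hydride reduction of the ester (LiAlH4) gives the primary alcohol without base strong enough to move the β,γ-alkene or epimerise C9.

Step 14
Reactants: 19 15-(tert-butyldimethylsilyloxy)drim-8(12)-en-11-ol
Product: 20 15-(tert-butyldimethylsilyloxy)drim-8(12)-en-11-al
Conditions: Dess–Martin periodinane, pyridine, CH2Cl2, 0 °C; used at once
Reagents that add atoms: none
Why: Dess–Martin oxidation under pyridine buffer is neutral and fast, so the β,γ-unsaturated aldehyde should form without C9 epimerisation or conjugation if used at once.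

Step 15
Reactants: 21 (R)-malic acid
Product: 23 (R)-malic acid 1-methyl ester, via O-trifluoroacetylmalic anhydride 22 (not isolated)
Conditions: (CF3CO)2O, 0 °C → rt; evaporate; MeOH, rt
Reagents that add atoms: methanol, CO
Why: Trifluoroacetic anhydride forms the cyclic O-acyl anhydride, which methanol opens at the carbonyl next to the acyloxy-bearing carbon (regioselective anhydride alcoholysis) and then deacylates, leaving the stereocentre untouched.

Step 16
Reactants: 23 (R)-malic acid 1-methyl ester
Product: 24 4-allyl 1-methyl (R)-malate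
Conditions: allyl bromide, KHCO3, DMF, rt
Reagents that add atoms: allyl bromide, C=CCBr
Why: SN2 O-alkylation of the carboxylate by allyl bromide under bicarbonate esterifies the acid while the secondary hydroxyl stays free.

Step 17
Reactants: 25 bromoacetyl bromide; 26 2-(trimethylsilyl)ethanol
Product: 27 2-(trimethylsilyl)ethyl bromoacetate
Conditions: pyridine, CH2Cl2, 0 °C
Reagents that add atoms: none
Why: Acylation of a primary alcohol by an acyl bromide is fast at 0 °C and the α-bromide is not displaced by pyridine in that time.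

Step 18
Reactants: 24 4-allyl 1-methyl (R)-malate; 27 2-(trimethylsilyl)ethyl bromoacetate
Product: 29 (1'R,2'S)-isocitrate triester (1'-methyl; 2'-allyl; 3'-[2-(trimethylsilyl)ethyl]), via dilithium alkoxide-enolate 28 (not isolated)
Conditions: LiN(SiMe3)2 (2.2 equiv), THF, −78 °C; 27, −78 → −40 °C; AcOH, −78 °C
Reagents that add atoms: none
Why: Frater–Seebach alkylation: the chelated alkoxide–enolate dianion is alkylated by the reactive α-bromo ester on the face anti to the C1' ester, which sets C2' as S (natural isocitrate configuration) while C1' (R) is kept as the alkoxide; the cold acetic acid quench is meant to prevent lactonisation.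

Step 19
Reactants: 29 (1'R,2'S)-isocitrate triester
Product: 30 O-trimethylsilyl ether of 29
Conditions: TMSCl, imidazole, CH2Cl2, 0 °C
Reagents that add atoms: chlorotrimethylsilane, C[Si](C)(C)Cl
Why: O-silylation with TMSCl and imidazole gives the silyl ether needed for step 20 and blocks γ-lactone formation.

Step 20
Reactants: 20 15-(tert-butyldimethylsilyloxy)drim-8(12)-en-11-al; 30 O-trimethylsilyl isocitrate triester
Product: 31 ether building block (C11–O–C1'; C15–OTBS; 1'-methyl, 2'-allyl, 3'-silylethyl esters)
Conditions: Me3SiOSO2CF3 (0.3 equiv), Et3SiH (1.5 equiv), CH2Cl2, −78 → −40 °C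
Reagents that add atoms: none
Why: Reductive etherification: Me3SiOTf turns aldehyde and silyl ether into a mixed silyl acetal and then an oxocarbenium ion that Et3SiH reduces at low temperature, so the C11–O bond forms with the C1'–O bond intact (C1' and C2' keep their configuration) and without base that could enolise C9.

Step 21
Reactants: 31 ether building block
Product: 32 acid (2'-CO2H free; C15–OTBS and 3'-silylethyl ester kept)
Conditions: Pd(PPh3)4 (5 mol %), morpholine, THF, rt; pH 3 work-up
Reagents that add atoms: none
Why: Palladium-catalysed deallylation (Tsuji–Trost type: the π-allyl complex formed from zerovalent palladium is captured by morpholine) frees the 2'-carboxyl only, since silyl ether, silylethyl ester and methyl ester do not ionise.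

Step 22
Reactants: 31 ether building block
Product: 33 hydroxy acid (C15–OH and 3'-CO2H free; 2'-allyl ester kept)
Conditions: (Me2N)3S+ Me3SiF2− (3 equiv), DMF, 0 °C → rt; aq. NH4Cl, then pH 3
Reagents that add atoms: none
Why: Fluoride attacks silicon in both groups, fragmenting the 2-(trimethylsilyl)ethyl ester to carboxylate and ethylene (β-elimination) and cleaving the Si–O bond of the silyl ether, while allyl and methyl esters are inert to this non-hydroxylic fluoride source.

Step 23
Reactants: 33 hydroxy acid
Product: 34 alcohol for unit 1 (C15–OH; 1'- and 3'-methyl esters, 2'-allyl ester)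
Conditions: Me3SiCHN2, toluene–MeOH (4:1), 0 °C
Reagents that add atoms: (trimethylsilyl)diazomethane, C[Si](C)(C)C=[N+]=[N-]
Why: Methyl ester formation with trimethylsilyldiazomethane is specific for the carboxylic acid, so the free C15–OH needs no protection.

Step 24
Reactants: 34 alcohol for unit 1; 32 acid
Product: 35 dimer (units 1 and 2; C15–OTBS on unit 2)
Conditions: 2-methyl-6-nitrobenzoic anhydride (1.3 equiv), DMAP, Et3N, CH2Cl2, rt
Reagents that add atoms: none
Why: Shiina esterification: the mixed anhydride with 2-methyl-6-nitrobenzoic acid is opened by DMAP to an acylpyridinium ion that acylates the neopentyl-type C15–OH at room temperature, conditions mild enough to spare C2' from epimerisation and the β-alkoxy ester from elimination.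

Step 25
Reactants: 35 dimer
Product: 36 dimer alcohol (C15–OH of unit 2 free)
Conditions: HF·pyridine, pyridine, THF, 0 °C → rt
Reagents that add atoms: none
Why: Buffered HF·pyridine cleaves the Si–O bond of the primary silyl ether (desilylation) while the silylethyl ester, which needs free fluoride, and all other esters survive.

Step 26
Reactants: 36 dimer alcohol; 32 acid
Product: 37 protected trimer (units 1, 2 and 3)
Conditions: 2-methyl-6-nitrobenzoic anhydride (1.3 equiv), DMAP, Et3N, CH2Cl2, rt
Reagents that add atoms: none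
Why: The same Shiina esterification joins the third unit; the acid partner is again 32, so no new building block is needed.

Step 27
Reactants: 37 protected trimer
Product: 38 trimer with both 3'-CO2H groups and C15–OH of unit 3 free (2'-allyl ester on the terminal isocitrate kept)
Conditions: (Me2N)3S+ Me3SiF2− (5 equiv), DMF, 0 °C → rt; aq. NH4Cl, then pH 3
Reagents that add atoms: none
Why: Fluoride-induced fragmentation of both 2-(trimethylsilyl)ethyl esters and Si–O cleavage of the last silyl ether occur together under the nearly neutral, anhydrous conditions already used in step 22.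

Step 28
Reactants: 38 trimer allyl ester
Product: 39 target
Conditions: Pd(PPh3)4 (10 mol %), morpholine, THF, rt; pH 3 work-up
Reagents that add atoms: none
Why: Palladium-catalysed deallylation with morpholine as allyl acceptor removes the last protecting group under conditions that leave the three exocyclic alkenes, the methyl esters and the β-alkoxy esters untouched.

**Compound list**

1 | acrolein | C=CC=O | starting material
2 | ethyl 2-(triphenylphosphoranylidene)propanoate | CCOC(=O)C(C)=P(c1ccccc1)(c1ccccc1)c1ccccc1 | starting material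
3 | ethyl (2E)-2-methylpenta-2,4-dienoate | C=C/C=C(\C)C(=O)OCC | intermediate
4 | (2E)-2-methylpenta-2,4-dien-1-ol | C=C/C=C(\C)CO | intermediate
5 | (E)-5-(tert-butyldimethylsilyloxy)-4-methylpenta-1,3-diene | C=C/C=C(\C)CO[Si](C)(C)C(C)(C)C | intermediate
6 | 2,6-dimethyl-1,4-benzoquinone | CC1=CC(=O)C=C(C)C1=O | starting material
7 | cis-fused adduct, (4aR,5R,8aS)-5-[(tert-butyldimethylsilyl)oxymethyl]-2,5,8a-trimethyl-4a,5,8,8a-tetrahydronaphthalene-1,4-dione | CC1=CC(=O)[C@@H]2[C@](C)(CO[Si](C)(C)C(C)(C)C)C=CC[C@]2(C)C1=O | intermediate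
8 | cis-fused 15-silyloxy-11-nordrim-2-ene-6,9-dione (5β-H; C8 epimer mixture) | CC1CC(=O)[C@@H]2[C@](C)(CO[Si](C)(C)C(C)(C)C)C=CC[C@]2(C)C1=O | intermediate
9 | trans-fused 15-silyloxy-11-nordrim-2-ene-6,9-dione (5α-H, 8α-CH3) | C[C@@H]1CC(=O)[C@H]2[C@](C)(CO[Si](C)(C)C(C)(C)C)C=CC[C@]2(C)C1=O | intermediate
10 | potassium C6 enolate of 9 | C[C@@H]1C=C([O-])[C@H]2[C@](C)(CO[Si](C)(C)C(C)(C)C)C=CC[C@]2(C)C1=O.[K+] | intermediate (not isolated)
11 | C6 enol triflate, 15-silyloxy-9-oxo-11-nordrima-2,6-dien-6-yl triflate | C[C@@H]1C=C(OS(=O)(=O)C(F)(F)F)[C@H]2[C@](C)(CO[Si](C)(C)C(C)(C)C)C=CC[C@]2(C)C1=O | intermediate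
12 | 15-silyloxy-11-nordrima-2,6-dien-9-one (5α-H, 8α-CH3) | C[C@@H]1C=C[C@H]2[C@](C)(CO[Si](C)(C)C(C)(C)C)C=CC[C@]2(C)C1=O | intermediate
13 | 15-(tert-butyldimethylsilyloxy)-11-nordriman-9-one (5α-H, 8α-CH3) | C[C@@H]1CC[C@H]2[C@](C)(CO[Si](C)(C)C(C)(C)C)CCC[C@]2(C)C1=O | intermediate
14 | potassium C9 enolate of 13 | CC=1CC[C@H]2[C@](C)(CO[Si](C)(C)C(C)(C)C)CCC[C@]2(C)C=1[O-].[K+] | intermediate (not isolated)
15 | C9 enol triflate, 15-silyloxy-11-nordrim-8-en-9-yl triflate | CC=1CC[C@H]2[C@](C)(CO[Si](C)(C)C(C)(C)C)CCC[C@]2(C)C=1OS(=O)(=O)C(F)(F)F | intermediate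
16 | methyl 15-(tert-butyldimethylsilyloxy)drim-8-en-11-oate | CC=1CC[C@H]2[C@](C)(CO[Si](C)(C)C(C)(C)C)CCC[C@]2(C)C=1C(=O)OC | intermediate
17 | lithium dienolate of 16 (C8=C12, C9=C11) | C=C1CC[C@H]2[C@](C)(CO[Si](C)(C)C(C)(C)C)CCC[C@]2(C)C1=C([O-])OC.[Li+] | intermediate (not isolated)
18 | methyl 15-(tert-butyldimethylsilyloxy)drim-8(12)-en-11-oate (9α-H) | C=C1CC[C@H]2[C@](C)(CO[Si](C)(C)C(C)(C)C)CCC[C@]2(C)[C@H]1C(=O)OC | intermediate
19 | 15-(tert-butyldimethylsilyloxy)drim-8(12)-en-11-ol | C=C1CC[C@H]2[C@](C)(CO[Si](C)(C)C(C)(C)C)CCC[C@]2(C)[C@H]1CO | intermediate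
20 | 15-(tert-butyldimethylsilyloxy)drim-8(12)-en-11-al | C=C1CC[C@H]2[C@](C)(CO[Si](C)(C)C(C)(C)C)CCC[C@]2(C)[C@H]1C=O | intermediate
21 | (R)-malic acid | O[C@@H](C(=O)O)CC(=O)O | starting material
22 | (R)-2-(trifluoroacetoxy)succinic anhydride | FC(F)(F)C(=O)O[C@H]1C(=O)OC(=O)C1 | intermediate (not isolated)
23 | (R)-malic acid 1-methyl ester | O[C@@H](C(=O)OC)CC(=O)O | intermediate
24 | 4-allyl 1-methyl (R)-malate | O[C@@H](C(=O)OC)CC(=O)OCC=C | intermediate
25 | bromoacetyl bromide | BrCC(Br)=O | starting material
26 | 2-(trimethylsilyl)ethanol | C[Si](C)(C)CCO | starting material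
27 | 2-(trimethylsilyl)ethyl bromoacetate | BrCC(=O)OCC[Si](C)(C)C | intermediate
28 | dilithium alkoxide–enolate of 24 | [Li+].[Li+].[O-][C@@H](C(=O)OC)C=C([O-])OCC=C | intermediate (not isolated)
29 | (1'R,2'S)-isocitrate 1'-methyl 2'-allyl 3'-[2-(trimethylsilyl)ethyl] triester | O[C@@H](C(=O)OC)[C@H](CC(=O)OCC[Si](C)(C)C)C(=O)OCC=C | intermediate
30 | O-trimethylsilyl ether of 29 | C[Si](C)(C)O[C@@H](C(=O)OC)[C@H](CC(=O)OCC[Si](C)(C)C)C(=O)OCC=C | intermediate
31 | ether building block: 15-silyloxyalbican-11-yl ether of 29 at O1' | C=C1CC[C@H]2[C@](C)(CO[Si](C)(C)C(C)(C)C)CCC[C@]2(C)[C@H]1CO[C@@H](C(=O)OC)[C@H](CC(=O)OCC[Si](C)(C)C)C(=O)OCC=C | intermediate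
32 | acid: 31 with free 2'-CO2H | C=C1CC[C@H]2[C@](C)(CO[Si](C)(C)C(C)(C)C)CCC[C@]2(C)[C@H]1CO[C@@H](C(=O)OC)[C@H](CC(=O)OCC[Si](C)(C)C)C(=O)O | intermediate
33 | hydroxy acid: 31 with free C15–OH and 3'-CO2H | C=C1CC[C@H]2[C@](C)(CO)CCC[C@]2(C)[C@H]1CO[C@@H](C(=O)OC)[C@H](CC(=O)O)C(=O)OCC=C | intermediate
34 | unit 1 alcohol: C15–OH, 1'- and 3'-methyl esters, 2'-allyl ester | C=C1CC[C@H]2[C@](C)(CO)CCC[C@]2(C)[C@H]1CO[C@@H](C(=O)OC)[C@H](CC(=O)OC)C(=O)OCC=C | intermediate
35 | dimer, C15–OTBS on unit 2 | C=C1CC[C@H]2[C@](C)(COC(=O)[C@@H](CC(=O)OCC[Si](C)(C)C)[C@@H](OC[C@H]3C(=C)CC[C@H]4[C@](C)(CO[Si](C)(C)C(C)(C)C)CCC[C@]34C)C(=O)OC)CCC[C@]2(C)[C@H]1CO[C@@H](C(=O)OC)[C@H](CC(=O)OC)C(=O)OCC=C | intermediate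
36 | dimer alcohol, C15–OH on unit 2 | C=C1CC[C@H]2[C@](C)(COC(=O)[C@@H](CC(=O)OCC[Si](C)(C)C)[C@@H](OC[C@H]3C(=C)CC[C@H]4[C@](C)(CO)CCC[C@]34C)C(=O)OC)CCC[C@]2(C)[C@H]1CO[C@@H](C(=O)OC)[C@H](CC(=O)OC)C(=O)OCC=C | intermediate
37 | protected trimer (two silylethyl esters, one allyl ester, C15–OTBS on unit 3) | C=C1CC[C@H]2[C@](C)(COC(=O)[C@@H](CC(=O)OCC[Si](C)(C)C)[C@@H](OC[C@H]3C(=C)CC[C@H]4[C@](C)(COC(=O)[C@@H](CC(=O)OCC[Si](C)(C)C)[C@@H](OC[C@H]5C(=C)CC[C@H]6[C@](C)(CO[Si](C)(C)C(C)(C)C)CCC[C@]56C)C(=O)OC)CCC[C@]34C)C(=O)OC)CCC[C@]2(C)[C@H]1CO[C@@H](C(=O)OC)[C@H](CC(=O)OC)C(=O)OCC=C | intermediate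
38 | trimer diacid alcohol, 2'-allyl ester on the terminal isocitrate | C=C1CC[C@H]2[C@](C)(COC(=O)[C@@H](CC(=O)O)[C@@H](OC[C@H]3C(=C)CC[C@H]4[C@](C)(COC(=O)[C@@H](CC(=O)O)[C@@H](OC[C@H]5C(=C)CC[C@H]6[C@](C)(CO)CCC[C@]56C)C(=O)OC)CCC[C@]34C)C(=O)OC)CCC[C@]2(C)[C@H]1CO[C@@H](C(=O)OC)[C@H](CC(=O)OC)C(=O)OCC=C | intermediate
39 | target | C=C1CC[C@H]2[C@](C)(COC(=O)[C@@H](CC(=O)O)[C@@H](OC[C@H]3C(=C)CC[C@H]4[C@](C)(COC(=O)[C@@H](CC(=O)O)[C@@H](OC[C@H]5C(=C)CC[C@H]6[C@](C)(CO)CCC[C@]56C)C(=O)OC)CCC[C@]34C)C(=O)OC)CCC[C@]2(C)[C@H]1CO[C@@H](C(=O)OC)[C@H](CC(=O)OC)C(=O)O | target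

**Step count and risks**

Total step count: 28. Longest linear sequence: 22 steps (steps 1–14, 20, 22, 23, 24, 25, 26, 27, 28).

Steps most likely to fail:

- **Step 20 (reductive etherification).** The electron-poor, hindered silyl ether may add too slowly to the activated aldehyde. Enolisation at C9 (epimerisation or migration of the alkene into conjugation) or loss of the C15 silyl ether could then outrun acetal formation and hydride transfer. The fallback makes the ether by displacement instead of reduction. It sets out from 29 and 19. A Mitsunobu reaction of 29 with chloroacetic acid (PPh3, diisopropyl azodicarboxylate) inverts C1' to give the (1'S,2'S) chloroacetate F1. Thiourea and NaHCO3 in ethanol free the (1'S,2'S) alcohol F2. Tf2O and 2,6-lutidine at −78 °C give the triflate F3. The sodium alkoxide of 19 (NaH, THF) displaces the triflate at −78 °C with inversion, and the route is rejoined at 31.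

- **Step 4 (key cycloaddition).** The inside methyl may keep the diene from reaching the s-cis conformer, the acid may decompose the diene, or the enantioface selection may be poor. The fallback gives up catalyst control in favour of resolution. It sets out from 5 and 6. BF3·OEt2 in CH2Cl2 at −78 °C, an achiral promoter that keeps the same regio- and endo-control, gives the racemic cis adduct F4. Preparative chromatography on a chiral stationary phase (amylose tris(3,5-dimethylphenylcarbamate)) delivers 7, where the route is rejoined.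

- **Step 12 (deconjugative protonation).** Enolisation of the hindered ester may be incomplete, the proton may be removed at C7 instead of C12, or protonation may return the conjugated ester. The fallback replaces the base by light. It sets out from 16 and comes back at 18. Irradiation at 254 nm in Et2O–MeOH with catalytic 1,2-dimethylimidazole causes a 1,5-hydrogen shift from the C12 methyl, which is syn to the ester, and the resulting dienol ketonises at C9 from the α face. It makes no compound outside the list (F0).

Further compounds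
F1 | step 20 | (1'S,2'S)-O-chloroacetyl isocitrate triester | ClCC(=O)O[C@H](C(=O)OC)[C@H](CC(=O)OCC[Si](C)(C)C)C(=O)OCC=C
F2 | step 20 | (1'S,2'S)-isocitrate triester (C1' epimer of 29) | O[C@H](C(=O)OC)[C@H](CC(=O)OCC[Si](C)(C)C)C(=O)OCC=C
F3 | step 20 | (1'S,2'S)-O-trifluoromethanesulfonyl isocitrate triester | FC(F)(F)S(=O)(=O)O[C@H](C(=O)OC)[C@H](CC(=O)OCC[Si](C)(C)C)C(=O)OCC=C
F4 | step 4 | racemic cis adduct (7 and its mirror image, 1:1) | CC1=CC(=O)[C@@H]2[C@](C)(CO[Si](C)(C)C(C)(C)C)C=CC[C@]2(C)C1=O.CC1=CC(=O)[C@H]2[C@@](C)(CO[Si](C)(C)C(C)(C)C)C=CC[C@@]2(C)C1=O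
F0 | step 12 | none | none
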